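**Retrosynthetic overview** (side-chain carbons numbered C1' at the benzylic CH2 to C11' at the carbinol carbon)

1. The C10'/C11' diol is made last from the ring carbonyl of an L-malic acid acetonide (two methyl groups from MeMgBr); the phenols are freed from MOM ethers in the same pot.
2. Key disconnection C8'–C9' (sp3–sp3): an (E)-allylic acetate on the aryl-geranyl unit plus the CH2 radical of the malic acid acetonide acid (as its NHPI ester), joined in a nickel-catalysed electroreductive decarboxylative coupling.
3. The allylic acetate comes from E-selective SeO2 oxidation of the terminal methyl group of a geranyl arene, itself made from an aryllithium and geranyl bromide (Ar–C1' bond).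
4. The aryl bromide comes from orcinol by MOM protection and NBS bromination, which fixes the site between OMOM and CH3.
5. No ring is built: the benzene ring is orcinol, and the only other ring (the dioxolanone of the malic acid building block) is bought and opened in the last step. No stereocentre is created; the single one is carried in from L-malic acid.

Assumption: the acetonide acid of natural L-malic acid, 2-[(4S)-2,2-dimethyl-5-oxo-1,3-dioxolan-4-yl]acetic acid, is bought as such (catalogue compound; otherwise one step from L-malic acid with 2,2-dimethoxypropane and an acid catalyst).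

**Route**

Step 1
Reactants: 1 orcinol (5-methylbenzene-1,3-diol)
Product: 2 1,3-bis(methoxymethoxy)-5-methylbenzene
Conditions: NaH (2.5 equiv), MOMCl (2.5 equiv), DMF, 0 °C → rt
Reagents that add atoms: chloromethyl methyl ether (MOMCl), COCCl
Why: Williamson-type O-alkylation of both sodium phenoxides (MOM protection) is clean in DMF and gives ethers that survive organolithium, oxidation and electrolysis conditions.

Step 2
Reactants: 2 1,3-bis(methoxymethoxy)-5-methylbenzene
Product: 3 2-bromo-1,5-bis(methoxymethoxy)-3-methylbenzene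
Conditions: NBS (1.0 equiv), MeCN, 0 °C
Reagents that add atoms: N-bromosuccinimide (NBS), O=C1CCC(=O)N1Br
Why: Electrophilic aromatic bromination goes to the position para to one MOM ether and ortho to the other and to the methyl group, the less hindered of the two doubly activated sites, as is usual for orcinol diethers.

Step 3
Reactants: 3 2-bromo-1,5-bis(methoxymethoxy)-3-methylbenzene; 4 geranyl bromide [(2E)-1-bromo-3,7-dimethylocta-2,6-diene]
Product: 6 2-[(2E)-3,7-dimethylocta-2,6-dien-1-yl]-1,5-bis(methoxymethoxy)-3-methylbenzene, via aryllithium 5 (not isolated)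
Conditions: n-BuLi (1.05 equiv), THF, −78 °C; then CuBr·SMe2 (10 mol%), 4 (1.1 equiv), −78 → 0 °C
Reagents that add atoms: none
Why: Bromine–lithium exchange followed by copper-catalysed SN2 allylation at the primary allylic carbon keeps the E alkene of geranyl bromide, and the SN2' alternative would have to build a quaternary benzylic carbon, so the linear product dominates.

Step 4
Reactants: 6 2-[(2E)-3,7-dimethylocta-2,6-dien-1-yl]-1,5-bis(methoxymethoxy)-3-methylbenzene
Product: 7 (2E,6E)-8-[2,4-bis(methoxymethoxy)-6-methylphenyl]-2,6-dimethylocta-2,6-dien-1-ol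
Conditions: SeO2 (10 mol%), t-BuOOH (3 equiv), salicylic acid (10 mol%), CH2Cl2, 0 °C → rt
Reagents that add atoms: tert-butyl hydroperoxide, CC(C)(C)OO (net source of the new oxygen atom, passed on through selenium dioxide, O=[Se]=O)
Why: Riley allylic oxidation (ene reaction, then [2,3]-sigmatropic shift) attacks the E-methyl group of the terminal trisubstituted alkene and gives the (E)-allylic alcohol; the internal alkene is the competing site.

Step 5
Reactants: 7 (2E,6E)-8-[2,4-bis(methoxymethoxy)-6-methylphenyl]-2,6-dimethylocta-2,6-dien-1-ol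
Product: 8 (2E,6E)-8-[2,4-bis(methoxymethoxy)-6-methylphenyl]-2,6-dimethylocta-2,6-dien-1-yl acetate
Conditions: Ac2O (1.5 equiv), pyridine, DMAP (5 mol%), CH2Cl2, 0 °C → rt
Reagents that add atoms: acetic anhydride, CC(=O)OC(C)=O
Why: DMAP-catalysed acylation of the primary allylic alcohol installs a non-basic leaving group for the nickel step without touching the MOM ethers or the alkenes.

Step 6
Reactants: 8 (2E,6E)-8-[2,4-bis(methoxymethoxy)-6-methylphenyl]-2,6-dimethylocta-2,6-dien-1-yl acetate; 9 2-[(4S)-2,2-dimethyl-5-oxo-1,3-dioxolan-4-yl]acetic acid (acetonide of L-malic acid)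
Product: 11 (5S)-5-{(3E,7E)-9-[2,4-bis(methoxymethoxy)-6-methylphenyl]-3,7-dimethylnona-3,7-dien-1-yl}-2,2-dimethyl-1,3-dioxolan-4-one, via NHPI ester 10 (not isolated)
Conditions: 9 (1.8 equiv), N-hydroxyphthalimide, DIC, CH2Cl2, rt, then solvent swap; 8, NiBr2·DME (10 mol%), 4,4',4''-tri-tert-butyl-2,2':6',2''-terpyridine (12 mol%), LiCl, DMF, Mg anode / RVC cathode, undivided cell, 5 mA, 2.5 F/mol, rt
Reagents that add atoms: none
Why: Proposed new method: a nickel-electrocatalysed decarboxylative alkyl–allyl coupling of a redox-active ester with a 2-methyl-substituted (prenyl-tail) allylic acetate, forming the C8'–C9' bond. Cathodically formed zerovalent nickel adds oxidatively to the allylic acetate; monovalent nickel or the cathode transfers one electron to the NHPI ester, which loses phthalimide anion and CO2 to give the primary CH2 radical next to the dioxolanone (a β-oxygenated radical that does not fragment); the divalent allylnickel captures this radical, and the trivalent alkyl(allyl)nickel reductively eliminates at the unsubstituted CH2 terminus. The tridentate ligand favours the σ-allyl bound at the primary carbon, so the E alkene is not scrambled, and the stereocentre of 9 is not a reacting centre and is carried over unchanged. The closest known reaction types are the nickel-electrocatalytic decarboxylative alkenylation of redox-active esters with vinyl iodides and the zinc-driven nickel-catalysed reductive coupling of alkyl halides with allylic acetates or carbonates; new here is the electrochemical pairing of a redox-active ester with a prenyl-tail allylic acetate.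

Step 7
Reactants: 11 (5S)-5-{(3E,7E)-9-[2,4-bis(methoxymethoxy)-6-methylphenyl]-3,7-dimethylnona-3,7-dien-1-yl}-2,2-dimethyl-1,3-dioxolan-4-one
Product: 13 4-[(2E,6E,10S)-10,11-dihydroxy-3,7,11-trimethyldodeca-2,6-dien-1-yl]-5-methylbenzene-1,3-diol, via bis-MOM diol 12 (not isolated)
Conditions: MeMgBr (6 equiv), THF, 0 °C → rt; then MeOH, HCl (to ca. 1 M), rt → 40 °C
Reagents that add atoms: methylmagnesium bromide, C[Mg]Br
Why: Double Grignard addition to the dioxolanone carbonyl (ring opening, loss of acetone, second addition) gives the secondary/tertiary diol with the L-malic acid stereocentre untouched, and acidic methanol then cleaves the two MOM acetals by acetal exchange.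

**Compound list**

1 | orcinol (5-methylbenzene-1,3-diol) | Cc1cc(O)cc(O)c1 | starting material
2 | 1,3-bis(methoxymethoxy)-5-methylbenzene | COCOc1cc(C)cc(OCOC)c1 | intermediate
3 | 2-bromo-1,5-bis(methoxymethoxy)-3-methylbenzene | COCOc1cc(C)c(Br)c(OCOC)c1 | intermediate
4 | geranyl bromide, (2E)-1-bromo-3,7-dimethylocta-2,6-diene | CC(C)=CCC/C(C)=C/CBr | starting material
5 | [2,4-bis(methoxymethoxy)-6-methylphenyl]lithium | [Li]c1c(C)cc(OCOC)cc1OCOC | intermediate (not isolated)
6 | 2-[(2E)-3,7-dimethylocta-2,6-dien-1-yl]-1,5-bis(methoxymethoxy)-3-methylbenzene | COCOc1cc(C)c(C/C=C(\C)CCC=C(C)C)c(OCOC)c1 | intermediate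
7 | (2E,6E)-8-[2,4-bis(methoxymethoxy)-6-methylphenyl]-2,6-dimethylocta-2,6-dien-1-ol | COCOc1cc(C)c(C/C=C(\C)CC/C=C(\C)CO)c(OCOC)c1 | intermediate
8 | (2E,6E)-8-[2,4-bis(methoxymethoxy)-6-methylphenyl]-2,6-dimethylocta-2,6-dien-1-yl acetate | COCOc1cc(C)c(C/C=C(\C)CC/C=C(\C)COC(C)=O)c(OCOC)c1 | intermediate
9 | 2-[(4S)-2,2-dimethyl-5-oxo-1,3-dioxolan-4-yl]acetic acid | OC(=O)C[C@@H]1OC(C)(C)OC1=O | starting material
10 | 1,3-dioxoisoindolin-2-yl 2-[(4S)-2,2-dimethyl-5-oxo-1,3-dioxolan-4-yl]acetate | O=C(C[C@@H]1OC(C)(C)OC1=O)ON1C(=O)c2ccccc2C1=O | intermediate (not isolated)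
11 | (5S)-5-{(3E,7E)-9-[2,4-bis(methoxymethoxy)-6-methylphenyl]-3,7-dimethylnona-3,7-dien-1-yl}-2,2-dimethyl-1,3-dioxolan-4-one | COCOc1cc(C)c(C/C=C(\C)CC/C=C(\C)CC[C@@H]2OC(C)(C)OC2=O)c(OCOC)c1 | intermediate
12 | (3S,6E,10E)-12-[2,4-bis(methoxymethoxy)-6-methylphenyl]-2,6,10-trimethyldodeca-6,10-diene-2,3-diol | COCOc1cc(C)c(C/C=C(\C)CC/C=C(\C)CC[C@H](O)C(C)(C)O)c(OCOC)c1 | intermediate (not isolated)
13 | 4-[(2E,6E,10S)-10,11-dihydroxy-3,7,11-trimethyldodeca-2,6-dien-1-yl]-5-methylbenzene-1,3-diol | C/C(=C\Cc1c(C)cc(O)cc1O)CC/C=C(\C)CC[C@H](O)C(C)(C)O | target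

**Totals**

Total step count: 7. Longest linear sequence: 7 steps (orcinol 1 to target 13); geranyl bromide 4 and acid 9 enter as bought materials.

**Three steps most likely to fail**

Step 6, the proposed new coupling. The risks are allyl homocoupling, the branched isomer and partial loss of E geometry at C6'=C7'. The fallback uses known chemistry, sets out from alcohol 7 and comes back at dioxolanone 11. Alcohol 7 is converted with CBr4 and PPh3 into the allylic bromide 2-[(2E,6E)-8-bromo-3,7-dimethylocta-2,6-dien-1-yl]-1,5-bis(methoxymethoxy)-3-methylbenzene F4. The dianion of bought dimethyl (S)-malate F5 (LiN(iPr)2, 2.2 equiv, THF, −78 → −20 °C) is alkylated by F4 at C3 in a Fráter–Seebach alkylation, an SN2 reaction at the primary allylic carbon that keeps the E alkene, to give dimethyl (2S,3R)-2-hydroxy-3-{(2E,6E)-8-[2,4-bis(methoxymethoxy)-6-methylphenyl]-2,6-dimethylocta-2,6-dien-1-yl}butanedioate F6. LiOH gives the corresponding (2S,3R)-butanedioic acid F7. 2,2-Dimethoxypropane with PPTS closes the dioxolanone on the α-hydroxy acid only, giving (2R,4E,8E)-10-[2,4-bis(methoxymethoxy)-6-methylphenyl]-2-[(4S)-2,2-dimethyl-5-oxo-1,3-dioxolan-4-yl]-4,8-dimethyldeca-4,8-dienoic acid F8. Barton reductive decarboxylation (N-hydroxypyridine-2-thione and DCC to the 2-thioxopyridin-1(2H)-yl ester F9, not isolated, then t-BuSH and visible light) removes the extra carboxyl group and gives 11. The additional stereocentre at C3 is erased in this last operation and the malic acid centre is never touched.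

Step 4, the SeO2 oxidation. The risks are competing oxidation at the internal alkene and over-oxidation to the enal. The fallback sets out from bromide 3 (through aryllithium 5) and comes back at alcohol 7. Bought geranyl acetate F1 is oxidised under the same SeO2/t-BuOOH conditions to (2E,6E)-8-hydroxy-3,7-dimethylocta-2,6-dien-1-yl acetate F2; here the allylic acetate deactivates the 2,3-alkene, so only the terminal alkene reacts. Aryllithium 5 is transmetalated with ZnCl2 to [2,4-bis(methoxymethoxy)-6-methylphenyl]zinc chloride F3 (not isolated). F3 couples with F2 under Pd(PPh3)4 catalysis in THF (Negishi-type allylic arylation at the primary terminus with retention of the E alkene; the free primary alcohol is tolerated by the arylzinc) to give 7 directly.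

Step 7, the one-pot Grignard addition and acidic MOM cleavage. The risk is acid-promoted cyclisation of the freed ortho-prenylated phenol or of the tertiary alcohol onto an alkene. The fallback reverses the order so that acid is used before the tertiary alcohol exists; it sets out from 11 and comes back at 13. HCl in MeOH at rt cleaves both MOM ethers and methanolyses the dioxolanone to methyl (2S,5E,9E)-11-(2,4-dihydroxy-6-methylphenyl)-2-hydroxy-5,9-dimethylundeca-5,9-dienoate F10, which is isolated. MeMgBr (7 equiv, THF, 0 °C → rt) then adds twice to the ester of the unprotected triol and gives 13 after a neutral NH4Cl work-up.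

**Further compounds**

F1 | step 4 | geranyl acetate, (2E)-3,7-dimethylocta-2,6-dien-1-yl acetate (bought) | CC(C)=CCC/C(C)=C/COC(C)=O
F2 | step 4 | (2E,6E)-8-hydroxy-3,7-dimethylocta-2,6-dien-1-yl acetate | CC(=O)OC/C=C(\C)CC/C=C(\C)CO
F3 | step 4 | [2,4-bis(methoxymethoxy)-6-methylphenyl]zinc chloride (not isolated) | Cl[Zn]c1c(C)cc(OCOC)cc1OCOC
F4 | step 6 | 2-[(2E,6E)-8-bromo-3,7-dimethylocta-2,6-dien-1-yl]-1,5-bis(methoxymethoxy)-3-methylbenzene | COCOc1cc(C)c(C/C=C(\C)CC/C=C(\C)CBr)c(OCOC)c1
F5 | step 6 | dimethyl (S)-malate (bought) | COC(=O)C[C@H](O)C(=O)OC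
F6 | step 6 | dimethyl (2S,3R)-2-hydroxy-3-{(2E,6E)-8-[2,4-bis(methoxymethoxy)-6-methylphenyl]-2,6-dimethylocta-2,6-dien-1-yl}butanedioate | COC(=O)[C@@H](O)[C@@H](C/C(C)=C/CC/C(C)=C/Cc1c(C)cc(OCOC)cc1OCOC)C(=O)OC
F7 | step 6 | (2S,3R)-2-hydroxy-3-{(2E,6E)-8-[2,4-bis(methoxymethoxy)-6-methylphenyl]-2,6-dimethylocta-2,6-dien-1-yl}butanedioic acid | OC(=O)[C@@H](O)[C@@H](C/C(C)=C/CC/C(C)=C/Cc1c(C)cc(OCOC)cc1OCOC)C(=O)O
F8 | step 6 | (2R,4E,8E)-10-[2,4-bis(methoxymethoxy)-6-methylphenyl]-2-[(4S)-2,2-dimethyl-5-oxo-1,3-dioxolan-4-yl]-4,8-dimethyldeca-4,8-dienoic acid | OC(=O)[C@H](C/C(C)=C/CC/C(C)=C/Cc1c(C)cc(OCOC)cc1OCOC)[C@@H]1OC(C)(C)OC1=O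
F9 | step 6 | 2-thioxopyridin-1(2H)-yl ester of F8 (Barton ester, not isolated) | S=C1C=CC=CN1OC(=O)[C@H](C/C(C)=C/CC/C(C)=C/Cc1c(C)cc(OCOC)cc1OCOC)[C@@H]1OC(C)(C)OC1=O
F10 | step 7 | methyl (2S,5E,9E)-11-(2,4-dihydroxy-6-methylphenyl)-2-hydroxy-5,9-dimethylundeca-5,9-dienoate | COC(=O)[C@@H](O)CC/C(C)=C/CC/C(C)=C/Cc1c(C)cc(O)cc1O
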